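Terpenoid numbering: ring A = C1–C5 and C10, ring B = C5–C10, side chain C11–C16 on C9. Ring B is a cyclohexene whose only alkene, C8=C9, lies opposite the C5–C6 edge, which is a Diels–Alder retron. Opening C6–C7 and C5–C10 unzips both decalin rings to an achiral acyclic trienal. In it C7=C8–C9=C10 is the diene, C5=C6 the dienophile, C1–C4 the tether, and a formyl group on C6 a traceless activator. One amine-catalysed intramolecular Diels–Alder reaction closes rings A and B and sets C5, quaternary C10 and transient C6. Decarbonylation, extension at C11 and a silicon-tethered ring-closing metathesis with a separately made (R)-carbinol butenolide (C16) finish the synthesis and fix the C13=C14 geometry.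

Key step: step 5

Remark on the chemistry: C13 carries C25H2OH and the butenolide is C17–C20. The bridgehead carbons of 22 and the hemiacetal carbon of 23 form as epimer mixtures and are drawn without configuration. These centres vanish in step 11.

Step 1
Reactants: 1 2,2-dimethylpent-4-enal; 2 diethyl [2-(methoxy(methyl)amino)-2-oxoethyl]phosphonate
Product: 3 (2E)-N-methoxy-N,4,4-trimethylhepta-2,6-dienamide
Conditions: NaH, THF, 0 °C to rt
Reagents that add atoms: phosphonate 2, CCOP(=O)(CC(=O)N(C)OC)OCC
Why: Horner–Wadsworth–Emmons olefination of a non-enolisable neopentyl-type aldehyde with a stabilised phosphonate anion should give the (E)-enamide, and the Weinreb amide is chosen because it survives hydroboration and cross-coupling and is later reduced to the aldehyde in one step.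

Step 2
Reactants: 4 but-2-yn-1-ol; 5 isopropenylmagnesium bromide
Product: 7 (2Z)-3-iodo-2-(prop-1-en-2-yl)but-2-en-1-ol, via oxamagnesacycle 6 (not isolated)
Conditions: 5 (3.5 equiv), CuI (10 mol %), THF, 0 °C to reflux; then I2, −78 °C to rt
Reagents that add atoms: isopropenylmagnesium bromide 5, C=C(C)[Mg]Br; iodine, II
Why: Hydroxyl-directed anti-carbomagnesiation of a propargylic alcohol puts the alkenyl group on the carbon next to the carbinol and magnesium on the distal carbon inside a five-membered chelate, so iodinolysis with retention fixes the tetrasubstituted C9=C10 geometry (iodine cis to CH2OH, methyl cis to isopropenyl).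

Step 3
Reactants: 3 (2E)-N-methoxy-N,4,4-trimethylhepta-2,6-dienamide; 7 (2Z)-3-iodo-2-(prop-1-en-2-yl)but-2-en-1-ol
Product: 9 (2E,8Z)-9-(hydroxymethyl)-N-methoxy-N,4,4,8,10-pentamethylundeca-2,8,10-trienamide, via B-alkyl-9-BBN borane 8 (not isolated)
Conditions: 3, 9-BBN, THF, 0 °C to rt; then 7, Pd(dppf)Cl2 (5 mol %), AsPh3, Cs2CO3, DMF–H2O, rt to 50 °C
Reagents that add atoms: none
Why: 9-BBN hydroborates only the monosubstituted alkene of 3, and the B-alkyl Suzuki–Miyaura coupling proceeds with retention at the alkenyl iodide, so tether carbon C1 ends up trans to C8, the outside position of the diene.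

Step 4
Reactants: 9 (2E,8Z)-9-(hydroxymethyl)-N-methoxy-N,4,4,8,10-pentamethylundeca-2,8,10-trienamide
Product: 10 (2E,8Z)-9-(hydroxymethyl)-4,4,8,10-tetramethylundeca-2,8,10-trienal
Conditions: iBu2AlH (2.5 equiv), THF, −78 °C; aq. Rochelle salt
Reagents that add atoms: none
Why: Weinreb amide reduction stops at the chelated tetrahedral aluminium intermediate, which collapses to the enal only on work-up, and one further equivalent of iBu2AlH is taken up by the free hydroxyl group.

Step 5
Reactants: 10 (2E,8Z)-9-(hydroxymethyl)-4,4,8,10-tetramethylundeca-2,8,10-trienal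
Product: 13 (1S,4aS,8aS)-4-(hydroxymethyl)-3,4a,8,8-tetramethyl-1,2,4a,5,6,7,8,8a-octahydronaphthalene-1-carbaldehyde (6α-formyldrim-8-en-11-ol), via trienal iminium ion 11 (not isolated), via cycloadduct iminium ion 12 (not isolated)
Conditions: (2S,5S)-5-benzyl-2-tert-butyl-3-methylimidazolidin-4-one·CF3SO3H (20 mol %), MeCN–H2O (98:2), 0 °C to rt
Reagents that add atoms: none
Why: The amine salt condenses with enal 10 to the (E)-iminium ion 11, whose lowered LUMO lets C5=C6 add suprafacially to the s-cis diene C7=C8–C9=C10 in a concerted, asynchronous [4+2] cycloaddition, and hydrolysis of 12 releases 13 and the amine. The closest known reaction type is the imidazolidinone-catalysed enantioselective intramolecular Diels–Alder reaction of 1,7,9-decatrienals (type 1, tether on the diene terminus). Ring B closes as the six-membered ring of the cycloaddition itself and ring A closes in the same event as the fused six-membered ring spanned by the four-carbon tether C1–C4 in a chair-like array. C6 and C5 are controlled by the catalyst, whose benzyl and tert-butyl groups cover one face of 11 and leave the Si face at C6 open, whereas C10 is relayed from them through the fixed C9=C10 geometry (C1 outside, methyl inside) and the endo mode, which places the C10 methyl group trans to H-5. The step needs endo (trans-fused) over exo (cis-fused) selectivity and fused over bridged regiochemistry: the exo mode would force the C4 gem-dimethyl group under the substituted C8–C9 bond, the C9 hydroxymethyl group acts as a built-in steric director against that folding, and the short tether allows only the fused adduct. Because C4 bears no hydrogen, dienamine formation and loss of conjugation cannot compete even if the reaction is slow.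

Step 6
Reactants: 13 6α-formyldrim-8-en-11-ol
Product: 14 [(4aS,8aS)-2,5,5,8a-tetramethyl-3,4,4a,5,6,7,8,8a-octahydronaphthalen-1-yl]methanol (drim-8-en-11-ol)
Conditions: RhCl(PPh3)3 (1.1 equiv), xylene, 130 °C
Reagents that add atoms: none
Why: Tsuji–Wilkinson decarbonylation (insertion into the formyl C–H bond, CO extrusion, reductive elimination) replaces the formyl group on C6 by hydrogen and erases the auxiliary stereocentre, while the tetrasubstituted alkene is too hindered to bind rhodium.

Step 7
Reactants: 14 drim-8-en-11-ol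
Product: 15 11-bromodrim-8-ene
Conditions: CBr4, PPh3, CH2Cl2, 0 °C; used without storage
Reagents that add atoms: carbon tetrabromide, BrC(Br)(Br)Br
Why: The Appel reaction displaces the alkoxyphosphonium ion at primary allylic C11 by bromide under neutral conditions and touches no stereocentre.

Step 8
Reactants: 15 11-bromodrim-8-ene; 16 2-methylprop-2-en-1-ol
Product: 18 2-methylidene-4-[(4aS,8aS)-2,5,5,8a-tetramethyl-3,4,4a,5,6,7,8,8a-octahydronaphthalen-1-yl]butan-1-ol, via dilithiated methallyl alcohol 17 (not isolated)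
Conditions: 16, nBuLi (2.1 equiv per 16), TMEDA, Et2O, 0 °C to rt; then 15, THF, −78 to 0 °C
Reagents that add atoms: 2-methylprop-2-en-1-ol 16, CC(=C)CO
Why: In this alkylation of an allylic alcohol C,O-dianion the allyl anion has two equivalent CH2 termini, so the nucleophile raises no regiochemical question, and SN2' attack at fully substituted C8 of 15 is sterically disfavoured against SN2 at C11 (forms C11–C12).

Step 9
Reactants: 19 furan-3-carbaldehyde; 20 allyltributylstannane
Product: 21 (1R)-1-(furan-3-yl)but-3-en-1-ol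
Conditions: Ti(OiPr)4 (10 mol %), (R)-BINOL (20 mol %), 4 Å MS, CH2Cl2, −20 °C
Reagents that add atoms: allyltributylstannane 20, C=CC[Sn](CCCC)(CCCC)CCCC
Why: In the Keck asymmetric allylation the (R)-BINOL titanium complex binds the aldehyde and should deliver the allyl group to the face that gives the (R)-carbinol, as for other aromatic aldehydes, which sets C16.

Step 10
Reactants: 21 (1R)-1-(furan-3-yl)but-3-en-1-ol
Product: 23 5-hydroxy-4-[(1R)-1-hydroxybut-3-en-1-yl]furan-2(5H)-one, via furan endoperoxide 22 (not isolated)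
Conditions: O2, hν, rose bengal, iPr2NEt, CH2Cl2, −78 °C
Reagents that add atoms: dioxygen, O=O
Why: Singlet oxygen adds [4+2] to the furan and the hindered amine removes the bridgehead proton remote from the substituent (Kornblum–DeLaMare fragmentation), so the carbonyl forms on the unsubstituted side, and the monosubstituted alkene is inert to singlet oxygen.

Step 11
Reactants: 23 5-hydroxy-4-[(1R)-1-hydroxybut-3-en-1-yl]furan-2(5H)-one
Product: 25 4-[(1R)-1-hydroxybut-3-en-1-yl]furan-2(5H)-one, via open-chain hydroxy acid 24 (not isolated)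
Conditions: NaBH4, EtOH, 0 °C; then 1 M HCl
Reagents that add atoms: none
Why: Borohydride reduces the ring-opened aldehyde tautomer of the hydroxybutenolide, and acidification lactonises the new CH2OH, which is cis to the carboxyl group, so the 4-substituted butenolide forms and C16 is untouched.

Step 12
Reactants: 25 4-[(1R)-1-hydroxybut-3-en-1-yl]furan-2(5H)-one; 26 dichlorodiisopropylsilane; 18 allylic alcohol of step 8
Product: 28 acyclic diisopropylsilyl bis-ether (C25–O–Si–O–C16), via chlorosilyl ether 27 (not isolated)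
Conditions: 25, 26, imidazole, CH2Cl2, 0 °C; then 18, rt
Reagents that add atoms: dichlorodiisopropylsilane 26, CC(C)[Si](Cl)(Cl)C(C)C
Why: In this stepwise silyl ether formation the bulky dichlorosilane reacts only once with the secondary alcohol, and the remaining Si–Cl bond then captures the primary allylic alcohol to give the unsymmetrical temporary tether.

Step 13
Reactants: 28 acyclic diisopropylsilyl bis-ether
Product: 29 eight-membered cyclic silaketal (1,3-dioxa-2-silacyclooct-5-ene) holding the (Z)-C13=C14 alkene
Conditions: second-generation Grubbs catalyst (10 mol %), toluene (2 mM), 80 °C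
Reagents that add atoms: none
Why: In this temporary silicon-tethered ring-closing metathesis the catalyst loads on the monosubstituted alkene and closes onto the 1,1-disubstituted alkene, the eight-membered ring can hold only a cis ring alkene so C25 and C15 end up cis, and the tetrasubstituted C8=C9 and electron-poor butenolide alkenes are inert.

Step 14
Reactants: 29 eight-membered cyclic silaketal
Product: 30 4-[(1R,3Z)-1-hydroxy-4-(hydroxymethyl)-6-[(4aS,8aS)-2,5,5,8a-tetramethyl-3,4,4a,5,6,7,8,8a-octahydronaphthalen-1-yl]hex-3-en-1-yl]furan-2(5H)-one (target)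
Conditions: HF·pyridine, THF, 0 °C to rt
Reagents that add atoms: none
Why: Fluoride-driven cleavage of both Si–O bonds under mildly acidic conditions frees the C25 and C16 hydroxyl groups without the base-induced damage a butenolide would suffer.

Compound list
1 | 2,2-dimethylpent-4-enal | C=CCC(C)(C)C=O | starting material
2 | diethyl [2-(methoxy(methyl)amino)-2-oxoethyl]phosphonate | CCOP(=O)(CC(=O)N(C)OC)OCC | starting material
3 | (2E)-N-methoxy-N,4,4-trimethylhepta-2,6-dienamide | C=CCC(C)(C)/C=C/C(=O)N(C)OC | intermediate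
4 | but-2-yn-1-ol | CC#CCO | starting material
5 | isopropenylmagnesium bromide | C=C(C)[Mg]Br | starting material
6 | oxamagnesacycle (3-methyl-4-isopropenyl-2,5-dihydro-1,2-oxamagnesole) | CC1=C(C(C)=C)CO[Mg]1 | intermediate
7 | (2Z)-3-iodo-2-(prop-1-en-2-yl)but-2-en-1-ol | C/C(I)=C(/CO)C(C)=C | intermediate
8 | B-alkyl-9-BBN borane from 3 | CON(C)C(=O)/C=C/C(C)(C)CCCB1C2CCCC1CCC2 | intermediate
9 | (2E,8Z)-9-(hydroxymethyl)-N-methoxy-N,4,4,8,10-pentamethylundeca-2,8,10-trienamide | CON(C)C(=O)/C=C/C(C)(C)CCC/C(C)=C(\CO)C(C)=C | intermediate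
10 | (2E,8Z)-9-(hydroxymethyl)-4,4,8,10-tetramethylundeca-2,8,10-trienal | O=C/C=C/C(C)(C)CCC/C(C)=C(\CO)C(C)=C | intermediate
11 | (E)-iminium triflate of 10 with the (2S,5S)-imidazolidinone | CN1[C@@H](C(C)(C)C)/[N+](=C/C=C/C(C)(C)CCC/C(C)=C(\CO)C(C)=C)[C@@H](Cc2ccccc2)C1=O.[O-]S(=O)(=O)C(F)(F)F | intermediate
12 | iminium triflate of cycloadduct 13 | CN1[C@@H](C(C)(C)C)/[N+](=C/[C@H]3CC(C)=C(CO)[C@@]4(C)CCCC(C)(C)[C@H]34)[C@@H](Cc2ccccc2)C1=O.[O-]S(=O)(=O)C(F)(F)F | intermediate
13 | (1S,4aS,8aS)-4-(hydroxymethyl)-3,4a,8,8-tetramethyl-1,2,4a,5,6,7,8,8a-octahydronaphthalene-1-carbaldehyde | CC1=C(CO)[C@@]2(C)CCCC(C)(C)[C@@H]2[C@@H](C=O)C1 | intermediate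
14 | [(4aS,8aS)-2,5,5,8a-tetramethyl-3,4,4a,5,6,7,8,8a-octahydronaphthalen-1-yl]methanol | CC1=C(CO)[C@@]2(C)CCCC(C)(C)[C@@H]2CC1 | intermediate
15 | 11-bromodrim-8-ene (5S,10S) | CC1=C(CBr)[C@@]2(C)CCCC(C)(C)[C@@H]2CC1 | intermediate
16 | 2-methylprop-2-en-1-ol | CC(=C)CO | starting material
17 | dilithiated 2-methylprop-2-en-1-ol | [Li]CC(=C)CO[Li] | intermediate
18 | 2-methylidene-4-[(4aS,8aS)-2,5,5,8a-tetramethyl-3,4,4a,5,6,7,8,8a-octahydronaphthalen-1-yl]butan-1-ol | CC1=C(CCC(=C)CO)[C@@]2(C)CCCC(C)(C)[C@@H]2CC1 | intermediate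
19 | furan-3-carbaldehyde | O=Cc1ccoc1 | starting material
20 | allyltributylstannane | C=CC[Sn](CCCC)(CCCC)CCCC | starting material
21 | (1R)-1-(furan-3-yl)but-3-en-1-ol | C=CC[C@@H](O)c1ccoc1 | intermediate
22 | furan endoperoxide (2,3,7-trioxabicyclo[2.2.1]hept-5-ene) of 21 | C=CC[C@@H](O)C1=CC2OOC1O2 | intermediate
23 | 5-hydroxy-4-[(1R)-1-hydroxybut-3-en-1-yl]furan-2(5H)-one | C=CC[C@@H](O)C1=CC(=O)OC1O | intermediate
24 | (2E,4R)-4-hydroxy-3-(hydroxymethyl)hepta-2,6-dienoic acid | C=CC[C@@H](O)/C(CO)=C/C(=O)O | intermediate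
25 | 4-[(1R)-1-hydroxybut-3-en-1-yl]furan-2(5H)-one | C=CC[C@@H](O)C1=CC(=O)OC1 | intermediate
26 | dichlorodiisopropylsilane | CC(C)[Si](Cl)(Cl)C(C)C | starting material
27 | chloro(diisopropyl)silyl ether of 25 | C=CC[C@@H](O[Si](Cl)(C(C)C)C(C)C)C1=CC(=O)OC1 | intermediate
28 | acyclic diisopropylsilyl bis-ether of 18 and 25 | CC1=C(CCC(=C)CO[Si](C(C)C)(C(C)C)O[C@H](CC=C)C3=CC(=O)OC3)[C@@]2(C)CCCC(C)(C)[C@@H]2CC1 | intermediate
29 | eight-membered cyclic silaketal, (Z)-C13=C14, (16R) | CC1=C(CC/C3=C/C[C@H](C4=CC(=O)OC4)O[Si](C(C)C)(C(C)C)OC3)[C@@]2(C)CCCC(C)(C)[C@@H]2CC1 | intermediate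
30 | 4-[(1R,3Z)-1-hydroxy-4-(hydroxymethyl)-6-[(4aS,8aS)-2,5,5,8a-tetramethyl-3,4,4a,5,6,7,8,8a-octahydronaphthalen-1-yl]hex-3-en-1-yl]furan-2(5H)-one | CC1=C(CC/C(=C/C[C@@H](O)C2=CC(=O)OC2)CO)[C@@]2(C)CCCC(C)(C)[C@@H]2CC1 | target

Total step count: 14. Longest linear sequence: 10 (steps 1, 3, 4, 5, 6, 7, 8, 12, 13, 14).

Steps most likely to fail

**Step 5.** The iminium ion may be too weak an activator. Dienophile carbon C5 has a quaternary neighbour and must bond to a fully substituted diene terminus. The reaction could therefore stall, lose its endo preference, or give way to acid-induced ionisation of the dienyl alcohol.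
- The fallback replaces catalysis by a covalently bound auxiliary and a much stronger chelating Lewis acid. It sets out from 1 (and uses 7) and returns at 13.
- Doebner–Knoevenagel condensation of 1 with malonic acid (pyridine, piperidine) should give (2E)-4,4-dimethylhepta-2,6-dienoic acid F1.
- Mixed-anhydride acylation of (S)-4-benzyloxazolidin-2-one (PivCl, Et3N, LiCl) should give the dienimide F2.
- Hydroboration with 9-BBN and coupling with 7 as in step 3 should give the trienimide F3.
- Me2AlCl (2.5 equiv, CH2Cl2, −30 °C, the first equivalent capping the hydroxyl group) forms the cationic chelate. In it the benzyl group covers the Re face at C6, and endo cycloaddition should give the imide cycloadduct F4.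
- EtSLi cleaves the auxiliary to the S-ethyl thioester F5, and iBu2AlH at −78 °C reduces F5 to 13.

**Step 13.** Closure of the eight-membered ring onto a 1,1-disubstituted alkene may be slower than intermolecular dimerisation through the monosubstituted alkene, or than alkene migration. The fallback trades the silicon tether for an ester tether and a six-membered ring, and moves butenolide formation to the end. It sets out from 18 (and uses 21) and returns at 30.
- MnO2 oxidises 18 to the 2-substituted acrolein F6, and Pinnick oxidation (NaClO2, NaH2PO4, 2-methylbut-2-ene) gives the 2-substituted acrylic acid F7.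
- Steglich esterification with 21 gives the acrylate ester F8.
- The second-generation Grubbs catalyst closes the (6R)-3,6-disubstituted 5,6-dihydropyran-2-one F9, whose ring enforces the same alkene geometry.
- iBu2AlH opens F9 to the furyl (Z)-enediol F10.
- Photooxygenation as in step 10 at −78 °C, where the furan should be consumed faster than the hindered C8=C9 alkene, gives the hydroxybutenolide F11.
- NaBH4 followed by acid, as in step 11, gives 30.

**Step 6.** Insertion of rhodium into the formyl C–H bond may be slow, because the group sits next to C5 and the C4 gem-dimethyl unit. β-Hydride elimination from the secondary alkyl rhodium intermediate could also compete with reductive elimination. The fallback removes the carbon by a radical chain instead. It sets out from 13 and returns at 14.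
- Pinnick oxidation gives the carboxylic acid F12.
- DCC coupling with 1-hydroxypyridine-2(1H)-thione gives the thiohydroxamate ester F13.
- Irradiation with visible light in the presence of tBuSH (Barton decarboxylation) delivers the C6 radical, which abstracts hydrogen to give 14.

Further compounds
F1 | step 5 | (2E)-4,4-dimethylhepta-2,6-dienoic acid | C=CCC(C)(C)/C=C/C(=O)O
F2 | step 5 | (4S)-4-benzyl-3-[(2E)-4,4-dimethylhepta-2,6-dienoyl]oxazolidin-2-one | O=C1OC[C@H](Cc2ccccc2)N1C(=O)/C=C/C(C)(C)CC=C
F3 | step 5 | (4S)-4-benzyl-3-[(2E,8Z)-9-(hydroxymethyl)-4,4,8,10-tetramethylundeca-2,8,10-trienoyl]oxazolidin-2-one | O=C1OC[C@H](Cc2ccccc2)N1C(=O)/C=C/C(C)(C)CCC/C(C)=C(\CO)C(C)=C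
F4 | step 5 | imide cycloadduct (5S,6S,10S) | CC1=C(CO)[C@@]2(C)CCCC(C)(C)[C@@H]2[C@@H](C(=O)N3[C@@H](Cc4ccccc4)COC3=O)C1
F5 | step 5 | S-ethyl thioester of the cycloadduct acid | CC1=C(CO)[C@@]2(C)CCCC(C)(C)[C@@H]2[C@@H](C(=O)SCC)C1
F6 | step 13 | 2-methylidene-4-(decalinyl)butanal | CC1=C(CCC(=C)C=O)[C@@]2(C)CCCC(C)(C)[C@@H]2CC1
F7 | step 13 | 2-methylidene-4-(decalinyl)butanoic acid | CC1=C(CCC(=C)C(=O)O)[C@@]2(C)CCCC(C)(C)[C@@H]2CC1
F8 | step 13 | (1R)-1-(furan-3-yl)but-3-en-1-yl ester of F7 | CC1=C(CCC(=C)C(=O)O[C@H](CC=C)c3ccoc3)[C@@]2(C)CCCC(C)(C)[C@@H]2CC1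
F9 | step 13 | (6R)-6-(furan-3-yl)-3-[2-(decalinyl)ethyl]-5,6-dihydropyran-2-one | CC1=C(CCC3=CC[C@H](c4ccoc4)OC3=O)[C@@]2(C)CCCC(C)(C)[C@@H]2CC1
F10 | step 13 | furyl (Z)-enediol | CC1=C(CC/C(=C/C[C@@H](O)c3ccoc3)CO)[C@@]2(C)CCCC(C)(C)[C@@H]2CC1
F11 | step 13 | 5-hydroxybutenolide of the full skeleton | CC1=C(CC/C(=C/C[C@@H](O)C3=CC(=O)OC3O)CO)[C@@]2(C)CCCC(C)(C)[C@@H]2CC1
F12 | step 6 | (1S,4aS,8aS)-4-(hydroxymethyl)-3,4a,8,8-tetramethyl-1,2,4a,5,6,7,8,8a-octahydronaphthalene-1-carboxylic acid | CC1=C(CO)[C@@]2(C)CCCC(C)(C)[C@@H]2[C@@H](C(=O)O)C1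
F13 | step 6 | 2-thioxopyridin-1(2H)-yl ester of F12 | CC1=C(CO)[C@@]2(C)CCCC(C)(C)[C@@H]2[C@@H](C(=O)ON3C=CC=CC3=S)C1
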